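The runs stem from a simulated flask from invented constants; noise was put on by code.

In a one-step world, partner and free catalyst turn left-handed substrate into left-handed product and nothing else touches either, so the two together stay at the charge of left-handed substrate, 50.0% of both substrates charged: call that the left-hand ceiling. Left-handed substrate is the limiting reagent of that world: 0.10 M of it meets 0.220 M of partner.

| flask | left-handed substrate | right-handed substrate | partner | free catalyst | precatalyst | temperature | remark | time |
|---|---|---|---|---|---|---|---|---|
| alder | 0.10 M | 0.10 M | 0.22 M | 1.3 mM | 10 mM | 2 °C | run made earlier |  |
| maple | 0.10 M | 0.10 M | 0.22 M | 3 mM | 10 mM | 52 °C | run made earlier |  |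
| Thursday's | 0.10 M | 0.10 M | 0.220 M | 2.0 mM | 10 mM | 10 °C |  | 6.0 min |
| Monday's | 0.10 M | 0.10 M | 0.220 M | 2.0 mM | 10 mM | −20 °C |  | 6.0 min |
| Wednesday's | 0.10 M | 0.10 M | 0.220 M | 2.0 mM | 10 mM | 70 °C |  | 6.0 min |
| Sunday's | 0.10 M | 0.10 M | 0.220 M | 2.0 mM | 10 mM | 40 °C |  | 6.0 min |

| alder: time / min | alder: left-handed product / % | maple: time / s | maple: left-handed product / % |
|---|---|---|---|
| 0.417 | 0 | 10.0 | 2.5 |
| 0.667 | 0 | 15.0 | 3.5 |
| 1.33 | 0 | 25.0 | 4.9 |
| 2.50 | 0.7 | 30.0 | 5.4 |
| 5.00 | 1.3 | 40.0 | 6.8 |

(readings scatter by 0.5 percentage points)

- free catalyst is single-handed; left-handed substrate and right-handed substrate are mirror images of each other, charged as a racemate, each of them at the stated concentration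

- which flask leads in amount of left-handed product, in percent of the left-handed substrate and right-handed substrate together charged ("all alike" within 1.5 percentage points) (Thursday's / Monday's / Wednesday's / Sunday's / all alike)
- how much left-handed product is there at the end, in percent of the left-handed substrate and right-handed substrate together charged: Thursday's
- how much left-handed product is there at the end, in percent of the left-handed substrate and right-handed substrate together charged: Monday's
- how much left-handed product is there at the end, in percent of the left-handed substrate and right-handed substrate together charged: Wednesday's
- how much left-handed product is there at the end, in percent of the left-handed substrate and right-handed substrate together charged: Sunday's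

With partner and free catalyst held steady (pseudo-first-order), left-handed product closes its gap to the ceiling exponentially, so each reading gives a one-step constant, which I scale to the 2.0 mM of free catalyst in the four flasks.

The maple run offers two ways to that constant, and they part. Its first reading gives 0.205 min⁻¹, more than the 0.146 min⁻¹ of its last. That looks like a flask slowing down. But run the last value backwards and it puts the first reading at 1.79%, where 2.5% stands: a gap of 0.71 percentage points against a scatter of 0.5 points. The scatter is the same at both readings, and the last stands 2.72 times as high, so I trust the last and keep the free catalyst alive.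

The alder run's last reading gives 0.00811 min⁻¹, a rough value under that scatter. The two constants together give a temperature steepness of 43.0 kJ mol⁻¹. My reckoning then runs 0.472% for Monday's, 3.97% for Thursday's, 19.0% for Sunday's and 43.4% for Wednesday's, which stays below the ceiling. I put Wednesday's first. On a repeat, the sum to watch is left-handed substrate plus left-handed product.

The forecast differs from my reckoning: it puts Sunday's first at 11.5%, with 3.2% for Wednesday's, 4.3% for Thursday's and 0.4% for Monday's, holding that “the catalyst is probably dying”.

The flasks give Wednesday's first at 42.2%, with 18.3% for Sunday's, 4.35% for Thursday's and 0.563% for Monday's.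

    precatalyst → racemization catalyst (k = 0.285 min⁻¹, Ea = 110 kJ mol⁻¹)
    partner + free catalyst + right-handed substrate → free catalyst + right-handed product (k = 394 M⁻² min⁻¹, Ea = 40.0 kJ mol⁻¹)
    left-handed substrate + racemization catalyst ⇌ right-handed substrate + racemization catalyst, rate k3*[racemization catalyst]*[left-handed substrate] forward; the back reaction follows from the equilibrium constant (k = 2950 M⁻¹ min⁻¹, Ea = 40.0 kJ mol⁻¹)
    partner + free catalyst + left-handed substrate → free catalyst + left-handed product (k = 807 M⁻² min⁻¹, Ea = 42.0 kJ mol⁻¹)
    (constants at 70 °C)

Of the 42 points by which Wednesday's leads Monday's, the largest single effect is what temperature does to the step from partner, free catalyst and left-handed substrate to left-handed product: with that effect taken away, the difference stands at −0.18 points. In Wednesday's the sum does not hold: at 6.00 min, 18.5% of left-handed substrate and 42.2% of left-handed product make 60.7%, more than the ceiling. The one-step world does not hold in Wednesday's, where racemization catalyst stands at 81.9% of the precatalyst charged. Sunday's left-handed product passes the same ceiling of 50.0%, reaching 53.6% after 60.0 min.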